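**Retrosynthetic overview**

1. Target 26 comes from the 1,3-trans tetralin-2,2-diester 20 by O8 benzylation, loss of one ester, kinetic protonation at C2, ester reduction and hydrogenolysis.
2. Ring B is the only ring that is made: a [5+1] annulation in which dimethyl malonate supplies C2 and forms C1–C2 (addition to an o-quinone methide) and C2–C3 (SN2 on an (S)-mesylate).
3. Feature used: the free C8–OH of ring A is ortho to C8a, so C1 (bearing the trimethoxyphenyl ring C) is an o-quinone methide carbon, and C2 is a single carbon lying between two electrophilic carbons, C1 and C3.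
4. Precursor 16 is assembled by MOM-directed ortho-lithiation at C8a onto 3,4,5-trimethoxybenzaldehyde (C1–C8a) and by aryl Grignard/CuI opening of benzyl (S)-glycidyl ether (C4–C4a, C3 stereocentre bought); ring A comes from 5-bromo-o-vanillin.
5. Order: rings A and C are bought, ring B closes in step 10; C3 is set by inversion and C1 thermodynamically in step 10, C2 in step 13.

Key step: step 10

Remark: lignan-type tetralin numbering is used (C1 aryl-bearing, C2 and C3 carrying the arms C9′ and C9, C4 the ring CH2, ring A = C4a, C5–C8, C8a). The epoxide whose CH2 opening leads to the (S)-mesylate is benzyl (S)-glycidyl ether, (2S)-2-[(benzyloxy)methyl]oxirane, because opening changes neither the stereocentre nor the CIP order.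

**Route**

Step 1
Reactants: 1 5-bromo-2-hydroxy-3-methoxybenzaldehyde
Product: 2 2-(benzyloxy)-5-bromo-3-methoxybenzaldehyde
Conditions: BnBr, K2CO3, DMF, rt
Reagents that add atoms: benzyl bromide, BrCc1ccccc1
Why: Williamson O-benzylation of the phenol, which installs the protecting group of the future O7.

Step 2
Reactants: 2 2-(benzyloxy)-5-bromo-3-methoxybenzaldehyde
Product: 4 2-(benzyloxy)-5-bromo-3-methoxyphenol, via aryl formate 3 (not isolated)
Conditions: mCPBA, CH2Cl2, rt; then K2CO3, MeOH, rt
Reagents that add atoms: mCPBA, OOC(=O)c1cccc(Cl)c1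
Why: Baeyer–Villiger (Dakin-type) oxidation in which the electron-rich aryl group migrates to give the formate, which is methanolysed to the phenol that becomes O8.

Step 3
Reactants: 4 2-(benzyloxy)-5-bromo-3-methoxyphenol
Product: 5 2-(benzyloxy)-5-bromo-1-methoxy-3-(methoxymethoxy)benzene
Conditions: MOMCl, iPr2NEt, CH2Cl2, 0 °C → rt
Reagents that add atoms: chloromethyl methyl ether, COCCl
Why: MOM protection of O8 gives a group that survives the organometallic steps and directs the lithiation of step 6.

Step 4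
Reactants: 5 2-(benzyloxy)-5-bromo-1-methoxy-3-(methoxymethoxy)benzene, 6 benzyl (S)-glycidyl ether
Product: 8 (2S)-1-(benzyloxy)-3-[4-(benzyloxy)-3-methoxy-5-(methoxymethoxy)phenyl]propan-2-ol, via arylmagnesium bromide 7 (not isolated)
Conditions: Mg turnings, THF, reflux; then CuI (10 mol %), 6, −30 → 0 °C; aq NH4Cl
Reagents that add atoms: none
Why: Copper-catalysed opening of the epoxide at its CH2 terminus by the aryl Grignard reagent (organocuprate epoxide opening) forms C4–C4a without touching the stereocentre, so the (S) configuration of 6 is carried into 8.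

Step 5
Reactants: 8 (2S)-1-(benzyloxy)-3-[4-(benzyloxy)-3-methoxy-5-(methoxymethoxy)phenyl]propan-2-ol
Product: 9 tert-butyldiphenylsilyl ether of 8
Conditions: TBDPSCl, imidazole, DMF, rt
Reagents that add atoms: tert-butyl(chloro)diphenylsilane, CC(C)(C)[Si](Cl)(c1ccccc1)c1ccccc1
Why: Silylation of the secondary alcohol with a bulky silyl group that is inert to n-BuLi and not prone to migrate to the aryllithium of step 6.

Step 6
Reactants: 9 tert-butyldiphenylsilyl ether of 8, 10 3,4,5-trimethoxybenzaldehyde
Product: 13 [2-[(2S)-3-(benzyloxy)-2-(tert-butyldiphenylsilyloxy)propyl]-5-(benzyloxy)-4-methoxy-6-(methoxymethoxy)phenyl](3,4,5-trimethoxyphenyl)methyl acetate (C1 epimers), via aryllithium 11 (not isolated), via lithium alkoxide 12 (not isolated)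
Conditions: n-BuLi, TMEDA, THF, −20 → 0 °C; 10, −78 °C; Ac2O, −78 °C → rt
Reagents that add atoms: acetic anhydride, CC(=O)OC(C)=O
Why: Directed ortho-metalation, in which the C8 OMOM group (a stronger director than the C6 OMe next to C5) steers lithiation to C8a, followed by addition to the aldehyde and acetylation of the alkoxide in the same flask so that the C1 oxygen is masked during steps 7 and 8; C1 forms as both epimers, which converge in step 10.

Step 7
Reactants: 13 benzylic acetate silyl ether
Product: 14 [2-[(2S)-3-(benzyloxy)-2-hydroxypropyl]-5-(benzyloxy)-4-methoxy-6-(methoxymethoxy)phenyl](3,4,5-trimethoxyphenyl)methyl acetate (C1 epimers)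
Conditions: Bu4NF, AcOH, THF, rt → 40 °C
Reagents that add atoms: none
Why: Fluoride desilylation buffered with acetic acid frees the C3 hydroxyl and leaves the acetate, the MOM ether and the benzyl ethers untouched.

Step 8
Reactants: 14 hydroxy acetate
Product: 15 [2-[(2S)-3-(benzyloxy)-2-(methanesulfonyloxy)propyl]-5-(benzyloxy)-4-methoxy-6-(methoxymethoxy)phenyl](3,4,5-trimethoxyphenyl)methyl acetate (C1 epimers)
Conditions: MsCl, Et3N, CH2Cl2, 0 °C
Reagents that add atoms: methanesulfonyl chloride, CS(Cl)(=O)=O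
Why: Mesylation of the only free hydroxyl with retention at C3, giving the (S)-mesylate.

Step 9
Reactants: 15 mesylate acetate
Product: 16 (2S)-1-(benzyloxy)-3-[4-(benzyloxy)-3-hydroxy-5-methoxy-2-[(4-methylbenzenesulfonyl)(3,4,5-trimethoxyphenyl)methyl]phenyl]propan-2-yl methanesulfonate (C1 epimers)
Conditions: TolSO2Na, CF3CO2H, CH2Cl2 (wet), 0 °C → rt
Reagents that add atoms: sodium 4-methylbenzenesulfinate, [Na+].[O-]S(=O)c1ccc(C)cc1
Why: Acid-mediated SN1 exchange in which the doubly benzylic, alkoxy-stabilised C1 acetate ionises and p-toluenesulfinic acid traps the cation at sulfur, while the same acid hydrolyses the aryl MOM ether; because the C3 oxygen is already a non-nucleophilic mesylate, isochroman closure onto the cation is excluded.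

Step 10
Reactants: 16 phenol sulfone mesylate, 17 dimethyl malonate
Product: 20 dimethyl (1S,3S)-7-(benzyloxy)-3-[(benzyloxy)methyl]-8-hydroxy-6-methoxy-1-(3,4,5-trimethoxyphenyl)-3,4-dihydronaphthalene-2,2(1H)-dicarboxylate, via o-quinone methide 18 (not isolated), via open-chain malonate adduct 19 (not isolated)
Conditions: 17 (1.2 equiv), Cs2CO3 (3 equiv), MeCN, 0 °C → 60 °C
Reagents that add atoms: none
Why: Proposed new method: Cs2CO3 deprotonates the C8 phenol, the phenoxide expels p-toluenesulfinate to give o-quinone methide 18, malonate adds at C1 to give 19, and the resulting tertiary malonate anion displaces the C3 mesylate to form C2–C3; the closest known reactions are base-triggered malonate additions to o-quinone methides released from 2-(sulfonylmethyl)phenols and alkylation of malonates by secondary sulfonates, here run as one cascade. Ring B closes by a 6-exo-tet SN2 displacement. C3 is set by inversion of the bought (S)-mesylate centre, and C1 is set under thermodynamic control, because the C8 phenoxide can re-expel the malonate carbon (retro-Michael and re-addition through the o-quinone methide) before and after closure, so the aryl group settles pseudoaxial, away from O8, and trans to the equatorial C3 arm. The step needs C-alkylation at C3 to win over elimination toward C4 and over intermolecular attack: conjugate addition is fast at 0 °C whereas the hindered mesylate reacts only on warming and then intramolecularly, the weakly basic malonate/Cs2CO3 pair limits E2, and O8 cannot reach C3 because such a ring would bridge meta positions of ring A.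

Step 11
Reactants: 20 phenol diester
Product: 21 dimethyl (1S,3S)-7,8-bis(benzyloxy)-3-[(benzyloxy)methyl]-6-methoxy-1-(3,4,5-trimethoxyphenyl)-3,4-dihydronaphthalene-2,2(1H)-dicarboxylate
Conditions: BnBr, K2CO3, DMF, 0 °C → rt
Reagents that add atoms: benzyl bromide, BrCc1ccccc1
Why: Williamson etherification of O8, which shuts off the retro-Michael opening of ring B before the hot and basic steps that follow.

Step 12
Reactants: 21 tribenzyl diester
Product: 22 methyl 7,8-bis(benzyloxy)-3-[(benzyloxy)methyl]-6-methoxy-1-(3,4,5-trimethoxyphenyl)-1,2,3,4-tetrahydronaphthalene-2-carboxylate (C1 and C3 as in 21; C2 epimers)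
Conditions: LiCl, H2O, DMSO, 150 °C
Reagents that add atoms: none
Why: Krapcho dealkoxycarbonylation, in which chloride demethylates one ester, the carboxylate loses CO2 and the enolate is protonated by water, leaving a C2 epimer mixture that step 13 converges.

Step 13
Reactants: 22 monoester (C2 epimers)
Product: 24 methyl (1S,2S,3S)-7,8-bis(benzyloxy)-3-[(benzyloxy)methyl]-6-methoxy-1-(3,4,5-trimethoxyphenyl)-1,2,3,4-tetrahydronaphthalene-2-carboxylate, via lithium enolate 23 (not isolated)
Conditions: LiN(iPr)2, THF, −78 → −40 °C; then 2,6-di-tert-butyl-4-methylphenol, −78 °C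
Reagents that add atoms: none
Why: Deprotonation and kinetic protonation of the ester enolate, in which allylic 1,3-strain and the peri C8 OBn hold the C1 aryl pseudoaxial so that the bulky phenol should deliver the proton to C2 from the face anti to the aryl (the C3 arm on the other face is the smaller flanking group), placing the ester cis to the aryl and trans to the C3 arm as in kinetic protonations of C2 enolates of 1-aryltetralin lignans.

Step 14
Reactants: 24 (1S,2S,3S)-monoester
Product: 25 [(1S,2S,3S)-7,8-bis(benzyloxy)-3-[(benzyloxy)methyl]-6-methoxy-1-(3,4,5-trimethoxyphenyl)-1,2,3,4-tetrahydronaphthalen-2-yl]methanol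
Conditions: LiAlH4, THF, 0 °C → rt
Reagents that add atoms: none
Why: Hydride reduction of the ester to the primary alcohol C9′ without touching any stereocentre or the benzyl ethers.

Step 15
Reactants: 25 tribenzyl alcohol
Product: 26 (1S,2S,3S)-2,3-bis(hydroxymethyl)-6-methoxy-1-(3,4,5-trimethoxyphenyl)-1,2,3,4-tetrahydronaphthalene-7,8-diol (target)
Conditions: H2 (1 atm), 10% Pd/C, EtOAc–MeOH, rt
Reagents that add atoms: none
Why: Hydrogenolysis of the two aryl benzyl ethers and the alkyl benzyl ether over Pd/C frees O7, O8 and O9, with no other reducible group and no stereocentre affected.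

**Compound list**

1 | 5-bromo-2-hydroxy-3-methoxybenzaldehyde | COc1cc(Br)cc(C=O)c1O | starting material
2 | 2-(benzyloxy)-5-bromo-3-methoxybenzaldehyde | COc1cc(Br)cc(C=O)c1OCc1ccccc1 | intermediate
3 | 2-(benzyloxy)-5-bromo-3-methoxyphenyl formate | COc1cc(Br)cc(OC=O)c1OCc1ccccc1 | intermediate
4 | 2-(benzyloxy)-5-bromo-3-methoxyphenol | COc1cc(Br)cc(O)c1OCc1ccccc1 | intermediate
5 | 2-(benzyloxy)-5-bromo-1-methoxy-3-(methoxymethoxy)benzene | COCOc1cc(Br)cc(OC)c1OCc1ccccc1 | intermediate
6 | benzyl (S)-glycidyl ether, (2S)-2-[(benzyloxy)methyl]oxirane | C1O[C@@H]1COCc1ccccc1 | starting material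
7 | [4-(benzyloxy)-3-methoxy-5-(methoxymethoxy)phenyl]magnesium bromide | COCOc1cc([Mg]Br)cc(OC)c1OCc1ccccc1 | intermediate
8 | (2S)-1-(benzyloxy)-3-[4-(benzyloxy)-3-methoxy-5-(methoxymethoxy)phenyl]propan-2-ol | COCOc1cc(C[C@@H](COCc2ccccc2)O)cc(OC)c1OCc1ccccc1 | intermediate
9 | tert-butyldiphenylsilyl ether of 8, (S) | COCOc1cc(C[C@@H](COCc2ccccc2)O[Si](c2ccccc2)(c2ccccc2)C(C)(C)C)cc(OC)c1OCc1ccccc1 | intermediate
10 | 3,4,5-trimethoxybenzaldehyde | COc1cc(C=O)cc(OC)c1OC | starting material
11 | C8a aryllithium of 9 (lithium between the OMOM carbon and the side-chain carbon) | COCOc1c([Li])c(C[C@@H](COCc2ccccc2)O[Si](c2ccccc2)(c2ccccc2)C(C)(C)C)cc(OC)c1OCc1ccccc1 | intermediate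
12 | lithium diarylmethoxide from 11 and 10 | COCOc1c(C(O[Li])c2cc(OC)c(OC)c(OC)c2)c(C[C@@H](COCc2ccccc2)O[Si](c2ccccc2)(c2ccccc2)C(C)(C)C)cc(OC)c1OCc1ccccc1 | intermediate
13 | diarylmethyl acetate with OMOM at C8 and (S)-OTBDPS side chain (C1 epimers) | COCOc1c(C(OC(C)=O)c2cc(OC)c(OC)c(OC)c2)c(C[C@@H](COCc2ccccc2)O[Si](c2ccccc2)(c2ccccc2)C(C)(C)C)cc(OC)c1OCc1ccccc1 | intermediate
14 | diarylmethyl acetate with free (S)-secondary alcohol (C1 epimers) | COCOc1c(C(OC(C)=O)c2cc(OC)c(OC)c(OC)c2)c(C[C@@H](COCc2ccccc2)O)cc(OC)c1OCc1ccccc1 | intermediate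
15 | diarylmethyl acetate with (S)-mesylate (C1 epimers) | COCOc1c(C(OC(C)=O)c2cc(OC)c(OC)c(OC)c2)c(C[C@@H](COCc2ccccc2)OS(C)(=O)=O)cc(OC)c1OCc1ccccc1 | intermediate
16 | C8 phenol with C1 aryl(tosyl)methyl group and (S)-mesylate side chain (C1 epimers) | COc1cc(C[C@@H](COCc2ccccc2)OS(C)(=O)=O)c(C(c2cc(OC)c(OC)c(OC)c2)S(=O)(=O)c2ccc(C)cc2)c(O)c1OCc1ccccc1 | intermediate
17 | dimethyl malonate | COC(=O)CC(=O)OC | starting material
18 | 2-(benzyloxy)-5-[(2S)-3-(benzyloxy)-2-(methanesulfonyloxy)propyl]-3-methoxy-6-[(3,4,5-trimethoxyphenyl)methylidene]cyclohexa-2,4-dien-1-one (o-quinone methide) | COC1=C(OCc2ccccc2)C(=O)C(=Cc2cc(OC)c(OC)c(OC)c2)C(C[C@@H](COCc2ccccc2)OS(C)(=O)=O)=C1 | intermediate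
19 | dimethyl 2-{[3-(benzyloxy)-2-hydroxy-4-methoxy-6-[(2S)-3-(benzyloxy)-2-(methanesulfonyloxy)propyl]phenyl](3,4,5-trimethoxyphenyl)methyl}malonate (C1 epimers, present as cesium salts) | COc1cc(C[C@@H](COCc2ccccc2)OS(C)(=O)=O)c(C(c2cc(OC)c(OC)c(OC)c2)C(C(=O)OC)C(=O)OC)c(O)c1OCc1ccccc1 | intermediate
20 | dimethyl (1S,3S)-7-(benzyloxy)-3-[(benzyloxy)methyl]-8-hydroxy-6-methoxy-1-(3,4,5-trimethoxyphenyl)-3,4-dihydronaphthalene-2,2(1H)-dicarboxylate (1,3-trans) | COc1cc2c(c(O)c1OCc1ccccc1)[C@H](c1cc(OC)c(OC)c(OC)c1)C(C(=O)OC)(C(=O)OC)[C@@H](COCc1ccccc1)C2 | intermediate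
21 | O8-benzyl ether of 20 | COc1cc2c(c(OCc3ccccc3)c1OCc1ccccc1)[C@H](c1cc(OC)c(OC)c(OC)c1)C(C(=O)OC)(C(=O)OC)[C@@H](COCc1ccccc1)C2 | intermediate
22 | C2 monoester, mixture of C2 epimers | COc1cc2c(c(OCc3ccccc3)c1OCc1ccccc1)[C@H](c1cc(OC)c(OC)c(OC)c1)C(C(=O)OC)[C@@H](COCc1ccccc1)C2 | intermediate
23 | lithium enolate of 22 | COC(O[Li])=C1[C@@H](c2cc(OC)c(OC)c(OC)c2)c2c(OCc3ccccc3)c(OCc3ccccc3)c(OC)cc2C[C@@H]1COCc1ccccc1 | intermediate
24 | methyl (1S,2S,3S)-7,8-bis(benzyloxy)-3-[(benzyloxy)methyl]-6-methoxy-1-(3,4,5-trimethoxyphenyl)-1,2,3,4-tetrahydronaphthalene-2-carboxylate (1,2-cis, 2,3-trans) | COc1cc2c(c(OCc3ccccc3)c1OCc1ccccc1)[C@H](c1cc(OC)c(OC)c(OC)c1)[C@H](C(=O)OC)[C@@H](COCc1ccccc1)C2 | intermediate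
25 | [(1S,2S,3S)-7,8-bis(benzyloxy)-3-[(benzyloxy)methyl]-6-methoxy-1-(3,4,5-trimethoxyphenyl)-1,2,3,4-tetrahydronaphthalen-2-yl]methanol | COc1cc2c(c(OCc3ccccc3)c1OCc1ccccc1)[C@H](c1cc(OC)c(OC)c(OC)c1)[C@H](CO)[C@@H](COCc1ccccc1)C2 | intermediate
26 | (1S,2S,3S)-2,3-bis(hydroxymethyl)-6-methoxy-1-(3,4,5-trimethoxyphenyl)-1,2,3,4-tetrahydronaphthalene-7,8-diol | COc1cc2c(c(O)c1O)[C@H](c1cc(OC)c(OC)c(OC)c1)[C@H](CO)[C@@H](CO)C2 | target

**Totals**

Total step count: 15. Longest linear sequence: 15 steps (1 → 26).

**Steps most likely to fail**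

1. Step 10 (proposed cascade). The process at risk is E2 loss of the mesylate toward C4, or stalling after the conjugate addition because the tertiary malonate anion does not displace the hindered, β-alkoxy secondary mesylate. The fallback reverses the order of the two bond formations and uses known chemistry throughout; it sets out from 15 and comes back at 20. Sodium dimethyl malonate (NaH, DMF, 60 °C) displaces the mesylate of 15 intermolecularly with inversion to give the C3 malonate F1. TolSO2Na and CF3CO2H, as in step 9, then exchange the acetate for the sulfone and free O8 to give the phenol sulfone F2. Cs2CO3 in MeCN releases the o-quinone methide, which the tethered malonate closes by an intramolecular Michael addition, with C1 again settling trans to the C3 arm by reversible addition, to give 20.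

2. Step 13. The process at risk is poor facial selectivity in the enolate protonation, since the C3 arm sits on the face opposite to the aryl. The fallback switches from kinetic to thermodynamic control; it sets out from 22 and comes back at 24. NaOMe in MeOH at reflux equilibrates C2 toward the epimer with the ester equatorial and trans to the C3 arm while the aryl stays pseudoaxial; the epimers are separated and the unwanted one is returned to the equilibration. No new compound is made.

3. Step 6. The process at risk is lithiation at a benzylic OCH2 group (followed by Wittig rearrangement) or at C5 instead of C8a. The fallback replaces C–H lithiation by an ortho-specific formylation; it sets out from 9 and comes back at 13. HCl in MeOH removes the aryl MOM group to give the phenol F3. MgCl2, Et3N and paraformaldehyde in MeCN at reflux formylate the only free position ortho to the phenol (C8a) to give the salicylaldehyde F4. MOMCl and iPr2NEt give the MOM-protected aldehyde F5. Addition of 3,4,5-trimethoxyphenylmagnesium bromide in THF at −78 °C, with an Ac2O quench, gives 13.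

**Further compounds**

F1 | step 10 | dimethyl 2-[(2S)-1-(benzyloxy)-3-{2-[acetoxy(3,4,5-trimethoxyphenyl)methyl]-4-(benzyloxy)-5-methoxy-3-(methoxymethoxy)phenyl}propan-2-yl]malonate | COCOc1c(C(OC(C)=O)c2cc(OC)c(OC)c(OC)c2)c(C[C@H](COCc2ccccc2)C(C(=O)OC)C(=O)OC)cc(OC)c1OCc1ccccc1
F2 | step 10 | dimethyl 2-[(2S)-1-(benzyloxy)-3-{4-(benzyloxy)-3-hydroxy-5-methoxy-2-[(4-methylbenzenesulfonyl)(3,4,5-trimethoxyphenyl)methyl]phenyl}propan-2-yl]malonate | COc1cc(C[C@H](COCc2ccccc2)C(C(=O)OC)C(=O)OC)c(C(c2cc(OC)c(OC)c(OC)c2)S(=O)(=O)c2ccc(C)cc2)c(O)c1OCc1ccccc1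
F0 | step 13 | none | none
F3 | step 6 | 2-(benzyloxy)-5-[(2S)-3-(benzyloxy)-2-(tert-butyldiphenylsilyloxy)propyl]-3-methoxyphenol | COc1cc(C[C@@H](COCc2ccccc2)O[Si](c2ccccc2)(c2ccccc2)C(C)(C)C)cc(O)c1OCc1ccccc1
F4 | step 6 | 3-(benzyloxy)-6-[(2S)-3-(benzyloxy)-2-(tert-butyldiphenylsilyloxy)propyl]-2-hydroxy-4-methoxybenzaldehyde | COc1cc(C[C@@H](COCc2ccccc2)O[Si](c2ccccc2)(c2ccccc2)C(C)(C)C)c(C=O)c(O)c1OCc1ccccc1
F5 | step 6 | 3-(benzyloxy)-6-[(2S)-3-(benzyloxy)-2-(tert-butyldiphenylsilyloxy)propyl]-4-methoxy-2-(methoxymethoxy)benzaldehyde | COCOc1c(C=O)c(C[C@@H](COCc2ccccc2)O[Si](c2ccccc2)(c2ccccc2)C(C)(C)C)cc(OC)c1OCc1ccccc1
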